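The n-C33 chain on C2 of the γ-pyrone ring is unbranched, unfunctionalised and free of stereocentres. It is therefore cut between two ordinary methylenes, C9' and C10' (counted from C2), where a traceless sp3–sp3 coupling leaves nothing to remove. In one flask 1-tetracosene is hydroborated at C1 with 9-BBN, and the B-alkylborane is cross-coupled (Pd/PCy3, alkyl–alkyl Suzuki–Miyaura) with 2-(9-bromononyl)-5-hydroxy-7-methoxychromone. This gives the target directly, and the hydrogen-bonded 5-OH/C4=O pair stays unprotected. The bromide precursor arises from 10-bromodecanoic acid (its C1 becomes pyrone C2, its C10 becomes C9') and symmetrical 2',6'-dihydroxy-4'-methoxyacetophenone.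

Key step: step 3

Remark: the side chain is read as n-tritriacontyl (9 + 24 carbons), numbered C1'–C33' outward from C2. The target has no stereocentre. Compounds 1, 3, 6 and 7 are taken as catalogue chemicals.

Step 1
Reactants: 1 10-bromodecanoic acid
Product: 2 10-bromodecanoyl chloride
Conditions: (COCl)2 (1.3 equiv), DMF (cat.), CH2Cl2, 0 °C to rt; evaporate
Reagents that add atoms: oxalyl chloride, O=C(Cl)C(=O)Cl
Why: Acid chloride formation with oxalyl chloride under DMF (Vilsmeier-type) catalysis runs near room temperature without base, leaves the primary C–Br bond alone and gives only gaseous by-products, so the crude chloride can be used after evaporation.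

Step 2
Reactants: 3 1-(2,6-dihydroxy-4-methoxyphenyl)ethan-1-one (2',6'-dihydroxy-4'-methoxyacetophenone); 2 10-bromodecanoyl chloride
Product: 5 2-(9-bromononyl)-5-hydroxy-7-methoxy-4H-chromen-4-one, via bromo beta-diketone 4 (not isolated)
Conditions: 3, LiHMDS (4.2 equiv), THF, −78 to −10 °C; 2, −78 to 0 °C; cold 1 M HCl wash; crude 4, p-TsOH·H2O (10 mol %), PhMe, 90 °C
Reagents that add atoms: none
Why: Claisen-type C-acylation of the trilithiated acetophenone (any O-acyl ester funnels to the same diketone by a Baker–Venkataraman acyl shift) followed by acid-catalysed cyclodehydration (6-exo-trig attack of a phenol OH on the chain ketone, then loss of water) should work because LiHMDS does not attack the C–Br bond at low temperature and because the two ortho OH groups of 3 are equivalent, so only one chromone can form and the remaining OH becomes the chelated 5-OH.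

Step 3
Reactants: 6 tetracos-1-ene; 7 9-borabicyclo[3.3.1]nonane (9-BBN-H); 5 2-(9-bromononyl)-5-hydroxy-7-methoxy-4H-chromen-4-one
Product: 9 5-hydroxy-7-methoxy-2-tritriacontyl-4H-chromen-4-one, via B-tetracosyl-9-BBN 8 (not isolated)
Conditions: 6 + 7 (1.5 equiv each), THF, 0 to 40 °C; then 5 (1.0 equiv), Pd(OAc)2 (4 mol %), PCy3 (8 mol %), K3PO4·H2O (2.5 equiv), THF, rt to 40 °C
Reagents that add atoms: none
Why: 9-BBN-H adds to the terminal C=C of 6 through a four-centre syn transition state that places boron on the unhindered C1, so the future C10' becomes the only primary B–C bond of 8; because this is complete before 5 is added, no B–H bond ever meets the C4=O or the C2=C3 bond of the pyrone. K3PO4·H2O turns 8 into a hydroxyborate, Pd(0)(PCy3)2 inserts into the primary C9'–Br bond of 5 by an SN2-type oxidative addition, the primary tetracosyl group (not the secondary bicyclic B–C bonds) is transferred to palladium, and reductive elimination forms C9'–C10'. The closest known reaction type is the room-temperature alkyl–alkyl Suzuki–Miyaura coupling of primary alkyl bromides bearing β-hydrogens with B-alkyl-9-BBN reagents, in which the bulky, electron-rich trialkylphosphine makes coupling faster than β-hydride elimination. No ring is closed and no stereocentre is created, so only chemoselectivity is at stake. The substrate secures it: the C–Br bond is the only site open to Pd(0), the 5-OH is locked in a hydrogen bond to C4=O and is a poor nucleophile towards the bromide, the phosphate is too weak to deprotonate the vinylogous C1'H2, and the extra base and borane cover reversible binding of the phenoxide to boron. Both handles (C=C and C–Br) vanish in the coupling, so the product is the target itself and no later redox or deprotection step is needed.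

Compound list
1 | 10-bromodecanoic acid | OC(=O)CCCCCCCCCBr | starting material
2 | 10-bromodecanoyl chloride | ClC(=O)CCCCCCCCCBr | intermediate
3 | 1-(2,6-dihydroxy-4-methoxyphenyl)ethan-1-one (2',6'-dihydroxy-4'-methoxyacetophenone) | CC(=O)c1c(O)cc(OC)cc1O | starting material
4 | 12-bromo-1-(2,6-dihydroxy-4-methoxyphenyl)dodecane-1,3-dione (bromo beta-diketone, drawn as the diketo tautomer) | O=C(CCCCCCCCCBr)CC(=O)c1c(O)cc(OC)cc1O | intermediate
5 | 2-(9-bromononyl)-5-hydroxy-7-methoxy-4H-chromen-4-one | BrCCCCCCCCCc1cc(=O)c2c(O)cc(OC)cc2o1 | intermediate
6 | tetracos-1-ene (1-tetracosene) | C=CCCCCCCCCCCCCCCCCCCCCCCC | starting material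
7 | 9-borabicyclo[3.3.1]nonane (9-BBN-H, sold as the dimer or as a THF solution) | B1C2CCCC1CCC2 | starting material
8 | 9-tetracosyl-9-borabicyclo[3.3.1]nonane (B-tetracosyl-9-BBN) | CCCCCCCCCCCCCCCCCCCCCCCCB1C2CCCC1CCC2 | intermediate
9 | 5-hydroxy-7-methoxy-2-tritriacontyl-4H-chromen-4-one | CCCCCCCCCCCCCCCCCCCCCCCCCCCCCCCCCc1cc(=O)c2c(O)cc(OC)cc2o1 | target

Total step count: 3
Longest linear sequence: 3 steps (1 → 2 → 5 → 9)

Steps most likely to fail

1. Step 3 (key step).
- **Risk:** Transmetalation may be slowed by reversible binding of the 5-phenoxide/C4=O chelate to boron or palladium, or by poor solubility of the waxy borane. β-Hydride elimination and hydrodebromination of the alkylpalladium intermediate could then take over.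
- **Fallback:** The same C–C bond is made before the heterocycle exists, and the ring is built last. The fallback sets out from 8, prepared from 6 and 7 as before. Coupling with commercial methyl 10-bromodecanoate (COC(=O)CCCCCCCCCBr) under Pd/PCy3 catalysis now runs on a plain bromo ester without phenol or pyrone, and should give methyl tetratriacontanoate F1. Claisen condensation of this ester with the LiHMDS-derived polyanion of 3 (THF, 0 to 50 °C, where the waxy ester stays dissolved) should give 1-(2,6-dihydroxy-4-methoxyphenyl)hexatriacontane-1,3-dione F2. Acid-catalysed cyclodehydration (p-TsOH, PhMe, 90 °C) comes back to the route at 9.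

2. Step 2.
- **Risk:** O-acylation or double acylation may compete, the enolisable acid chloride may form a ketene, and phenoxide or enolate may attack the primary bromide while the mixture warms.
- **Fallback:** The ring is made first and the chain is attached by vinylogous alkylation. The fallback sets out from 3. Claisen condensation with ethyl acetate (NaH, THF, reflux) should give 1-(2,6-dihydroxy-4-methoxyphenyl)butane-1,3-dione F3. Acid cyclodehydration should then give 5-hydroxy-7-methoxy-2-methyl-4H-chromen-4-one (eugenin) F4. Double deprotonation (LDA, 2.2 equiv, THF, −78 °C) forms the phenoxide/C2-methyl dienolate. This is alkylated at the exocyclic carbon with an excess of 1,8-dibromooctane (BrCCCCCCCCBr), which comes back to the route at 5. Compounds 1 and 2 are then not needed.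

3. Step 1.
- **Risk:** Chloride may exchange with the primary bromide under the Vilsmeier conditions, or the crude chloride may hydrolyse on handling.
- **Fallback:** No acid chloride is used. The fallback sets out from 1 and 3. Steglich esterification (DCC, cat. DMAP, CH2Cl2, 0 °C to rt, one equivalent of acid) should give 2-acetyl-3-hydroxy-5-methoxyphenyl 10-bromodecanoate F5. A Baker–Venkataraman O-to-C acyl shift (LiHMDS, 3.2 equiv, THF, −78 to 0 °C) comes back to the route at 4, which is cyclised as in step 2.

Further compounds
F1 | step 3 | methyl tetratriacontanoate | CCCCCCCCCCCCCCCCCCCCCCCCCCCCCCCCCC(=O)OC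
F2 | step 3 | 1-(2,6-dihydroxy-4-methoxyphenyl)hexatriacontane-1,3-dione | CCCCCCCCCCCCCCCCCCCCCCCCCCCCCCCCCC(=O)CC(=O)c1c(O)cc(OC)cc1O
F3 | step 2 | 1-(2,6-dihydroxy-4-methoxyphenyl)butane-1,3-dione | CC(=O)CC(=O)c1c(O)cc(OC)cc1O
F4 | step 2 | 5-hydroxy-7-methoxy-2-methyl-4H-chromen-4-one (eugenin) | Cc1cc(=O)c2c(O)cc(OC)cc2o1
F5 | step 1 | 2-acetyl-3-hydroxy-5-methoxyphenyl 10-bromodecanoate | CC(=O)c1c(O)cc(OC)cc1OC(=O)CCCCCCCCCBr
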